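Ring B is not carried through the synthesis but grown on the finished stereocentre. Cutting two of its bonds (C1-bearing carbon to the neighbouring CH; phenol carbon to methoxy carbon) leads back to an ynol silyl ether on C1 and methyl 3-bromocoumalate. Their [4+2] union with loss of CO2 builds ring B in one operation, with oxygen ortho to C1, bromine as the later OMe and the ester as the later styryl carbon. The precursor is a TIPS ynol ether whose propargylic carbon C1 holds ring A and the ring C benzyl group, phenols as MOM ethers; setting C1 therefore means separating aryl from alkynyl, not ring A from its near twin ring B.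

Key step: step 11

Abbreviations: MOM = methoxymethyl, TMS = trimethylsilyl, TIPS = tri(propan-2-yl)silyl; C1 = the stereocentre; ring A = 4-oxy-3-methoxyphenyl on C1, ring B = the ring built in step 11, ring C = 2,4-dioxyphenyl on the CH2, ring D = 3,5-dioxyphenyl of the styryl group.

Assumption (sense of induction): the facial sense of the nickel/pybox arylation in step 7 is assigned by analogy only, so the antipode of the commercial indanyl-pybox ligand that gives (S)-13 is the one used, and the configuration is confirmed on 14 before going on.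

Remark (descriptors): C1 keeps one spatial arrangement from step 7 to the target; its CIP letter is S throughout except in terminal alkyne 14 (R), where ethynyl ranks below aryl.

Remark (protecting groups): the aryl silyl ether formed in step 11 is not carried to the end, because methoxide cleaves it in step 12; it is replaced there by MOM so that one acid treatment finishes the synthesis.

Step 1
Reactants: 1 2,4-dihydroxyphenylacetic acid
Product: 2 methoxymethyl [2,4-bis(methoxymethoxy)phenyl]acetate
Conditions: MOMCl (4 equiv), i-Pr2NEt (5 equiv), CH2Cl2, 0 °C to rt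
Reagents that add atoms: chloromethyl methyl ether (MOMCl), COCCl
Why: Williamson-type O-alkylation: the α-chloro ether alkylates the carboxylate and both phenolates under amine base, and with the reagent in excess the ortho phenol is capped before it can lactonise onto the new ester.

Step 2
Reactants: 2 tris-MOM derivative of the ring C acid
Product: 3 [2,4-bis(methoxymethoxy)phenyl]acetaldehyde
Conditions: i-Bu2AlH (1.1 equiv), CH2Cl2, −78 °C; aq. potassium sodium tartrate
Reagents that add atoms: none
Why: Partial ester reduction with i-Bu2AlH: at −78 °C the aluminium hemiacetal (chelated by the MOM oxygen) does not collapse, so the aldehyde appears only on work-up and is not reduced further; it is carried on without storage.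

Step 3
Reactants: 3 ring C arylacetaldehyde; 4 ethynyltrimethylsilane
Product: 6 rac-1-[2,4-bis(methoxymethoxy)phenyl]-4-(trimethylsilyl)but-3-yn-2-ol, via lithium (trimethylsilyl)acetylide 5 (not isolated)
Conditions: 4, n-BuLi, THF, −78 °C; then 3, −78 °C; aq. NH4Cl
Reagents that add atoms: none
Why: Acetylide 1,2-addition to an aldehyde: the weakly basic lithium acetylide adds at −78 °C faster than it enolises the arylacetaldehyde, and a racemic carbinol suffices because this carbon is reset in step 7.

Step 4
Reactants: 6 racemic propargylic alcohol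
Product: 7 rac-[3-bromo-4-[2,4-bis(methoxymethoxy)phenyl]but-1-yn-1-yl]trimethylsilane
Conditions: CBr4, PPh3, CH2Cl2, 0 °C
Reagents that add atoms: tetrabromomethane, BrC(Br)(Br)Br
Why: Appel bromination under neutral conditions converts the secondary propargylic alcohol to the bromide, the silyl cap on the alkyne disfavouring SN2′ attack to a bromoallene and the MOM ethers being inert.

Step 5
Reactants: 8 4-bromo-2-methoxyphenol
Product: 9 4-bromo-2-methoxy-1-(methoxymethoxy)benzene
Conditions: MOMCl, i-Pr2NEt, CH2Cl2, 0 °C to rt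
Reagents that add atoms: chloromethyl methyl ether (MOMCl), COCCl
Why: Williamson-type protection of the phenol as its MOM ether, which is stable to the organolithium and organozinc chemistry that follows.

Step 6
Reactants: 9 MOM-protected ring A bromide
Product: 11 [3-methoxy-4-(methoxymethoxy)phenyl]boronic acid, via [3-methoxy-4-(methoxymethoxy)phenyl]lithium 10 (not isolated)
Conditions: n-BuLi, THF, −78 °C; B(Oi-Pr)3, −78 °C to rt; aq. NH4Cl (pH about 6)
Reagents that add atoms: triisopropyl borate, CC(C)OB(OC(C)C)OC(C)C; water, O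
Why: Bromine–lithium exchange, faster at −78 °C than ortho-lithiation beside the MOM ether, followed by borate trapping and near-neutral hydrolysis gives the arylboronic acid with the acetal intact.

Step 7
Reactants: 7 racemic propargylic bromide; 11 ring A boronic acid
Product: 13 [(3S)-4-[2,4-bis(methoxymethoxy)phenyl]-3-[3-methoxy-4-(methoxymethoxy)phenyl]but-1-yn-1-yl]trimethylsilane, via ethyl[3-methoxy-4-(methoxymethoxy)phenyl]zinc 12 (not isolated)
Conditions: 11, Et2Zn (3 equiv), toluene, 60 °C, volatiles removed; then 7, NiCl2(dme) (3 mol %), indanyl-pybox (4 mol %), DME, −20 °C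
Reagents that add atoms: none
Why: Enantioconvergent nickel/pybox Negishi arylation of a racemic secondary propargylic bromide: boron-to-zinc exchange supplies the ArZnEt nucleophile, both enantiomers of 7 are converted to one propargylic radical, and its capture by the chiral aryl–nickel complex sets C1 under ligand control.

Step 8
Reactants: 13 (S)-TMS alkyne
Product: 14 1-[(2R)-2-[3-methoxy-4-(methoxymethoxy)phenyl]but-3-yn-1-yl]-2,4-bis(methoxymethoxy)benzene
Conditions: K2CO3 (0.2 equiv), MeOH, rt
Reagents that add atoms: none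
Why: Base-catalysed methanolysis of the C(sp)–Si bond; catalytic carbonate in methanol is far too weak a base to remove the benzylic, propargylic C1–H, so neither allene formation nor racemisation is expected.

Step 9
Reactants: 14 terminal alkyne
Product: 17 [[(3S)-4-[2,4-bis(methoxymethoxy)phenyl]-3-[3-methoxy-4-(methoxymethoxy)phenyl]but-1-yn-1-yl]oxy]tri(propan-2-yl)silane, via lithium acetylide 15 (not isolated), via lithium ynolate 16 (not isolated)
Conditions: LiN(SiMe3)2 (2.2 equiv), THF, −78 °C; t-BuOOH (1.05 equiv, anhydrous in decane), −78 to 0 °C; i-Pr3SiOTf (1.2 equiv), −78 °C; hexane extraction, Et3N-deactivated silica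
Reagents that add atoms: tert-butyl hydroperoxide, CC(C)(C)OO; triisopropylsilyl trifluoromethanesulfonate, CC(C)[Si](C(C)C)(C(C)C)OS(=O)(=O)C(F)(F)F
Why: Oxidation of a lithium acetylide by lithium tert-butyl peroxide (electrophilic oxygen transfer with loss of tert-butoxide) gives the lithium ynolate, which the bulky silyl triflate traps on oxygen and not on carbon; the amide base deprotonates only the terminal alkyne and the hydroperoxide, not C1–H.

Step 10
Reactants: 18 methyl coumalate (methyl 2-oxo-2H-pyran-5-carboxylate)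
Product: 19 methyl 3-bromo-2-oxo-2H-pyran-5-carboxylate (methyl 3-bromocoumalate)
Conditions: Br2 (1.05 equiv), CH2Cl2, rt; then Et3N (1.1 equiv), 0 °C
Reagents that add atoms: bromine, BrBr
Why: Electrophilic bromination of the 2-pyranone by bromine addition and amine-induced loss of HBr (addition–elimination) occurs at C3, the only free nucleophilic ring position since C5 carries the ester.

Step 11
Reactants: 17 TIPS ynol ether on C1; 19 methyl 3-bromocoumalate
Product: 21 methyl 3-bromo-5-[(1S)-2-[2,4-bis(methoxymethoxy)phenyl]-1-[3-methoxy-4-(methoxymethoxy)phenyl]ethyl]-4-[[tri(propan-2-yl)silyl]oxy]benzoate, via bridged lactone cycloadduct 20 (not isolated)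
Conditions: 19 (1.5 equiv), toluene, 90 °C, Ar, sealed tube, base-washed glassware
Reagents that add atoms: none
Why: Proposed new method: the electron-rich ynol ether and the pyranone made electron-poor by its ester and bromine should combine in an inverse-electron-demand [4+2] cycloaddition, asynchronous to the point of a zwitterion, in which the nucleophilic alkyne carbon on C1 bonds to pyranone C6 and the silyloxy carbon to C3, after which bridged lactone 20 loses CO2 by retro-[4+2]; the closest known reaction type is the inverse-demand Diels–Alder/decarboxylation of methyl coumalate and 3-halo-2-pyranones with ynamines, enol ethers and ketene acetals, and silyl ynol ethers are known to tolerate comparable temperatures in the Danheiser benzannulation. Ring B is closed by an intermolecular [4+2] annulation (four carbons from the pyranone, two from the alkyne) and becomes aromatic through the cycloreversion itself, with no separate oxidation or elimination. No stereocentre is created: the bridgehead centres of 20 disappear with CO2, and C1 is a spectator sp3 carbon with no acidifying neighbour under neutral, base-free heating, so its configuration should carry over. The step needs regioselectivity, which matched polarisation supplies (the carbon of the ynol ether remote from oxygen is its nucleophilic end; C6 of the pyranone, β to the ester and vinylogous to the lactone carbonyl, is the electrophilic end), and it needs the cycloaddition to outrun the thermal 1,3-silyl shift of the ynol ether to a silylketene, for which the bulky TIPS group and the bromine at C3 were chosen.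

Step 12
Reactants: 21 ring B bromo silyl ether benzoate
Product: 23 methyl 3-[(1S)-2-[2,4-bis(methoxymethoxy)phenyl]-1-[3-methoxy-4-(methoxymethoxy)phenyl]ethyl]-4-hydroxy-5-methoxybenzoate, via bromophenol 22 (not isolated)
Conditions: NaOMe (8 equiv), CuBr (20 mol %), MeOH–DMF, 110 °C, Ar; aq. NH4Cl
Reagents that add atoms: sodium methoxide, [Na+].[O-]C
Why: Methoxide first cleaves the hindered aryl silyl ether, and the ortho-bromophenolate 22 then undergoes copper-catalysed Ullmann-type methoxylation, the reaction type that converts 5-bromovanillin into syringaldehyde; a methyl ester is degenerate toward methoxide, and MOM ethers and the non-acidified C1–H are untouched.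

Step 13
Reactants: 23 ring B methoxyphenol ester
Product: 24 methyl 3-[(1S)-2-[2,4-bis(methoxymethoxy)phenyl]-1-[3-methoxy-4-(methoxymethoxy)phenyl]ethyl]-5-methoxy-4-(methoxymethoxy)benzoate
Conditions: MOMCl (3 equiv), i-Pr2NEt (4 equiv), CH2Cl2, 0 to 40 °C
Reagents that add atoms: chloromethyl methyl ether (MOMCl), COCCl
Why: Williamson-type MOM protection of the hindered phenol by the small, highly reactive α-chloro ether, so that no phenolate can deactivate the aldehyde in the later olefination.

Step 14
Reactants: 24 tetra-MOM benzoate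
Product: 25 [3-[(1S)-2-[2,4-bis(methoxymethoxy)phenyl]-1-[3-methoxy-4-(methoxymethoxy)phenyl]ethyl]-5-methoxy-4-(methoxymethoxy)phenyl]methanol
Conditions: LiAlH4, THF, 0 °C
Reagents that add atoms: none
Why: Hydride reduction of the methyl benzoate to the benzylic alcohol; aryl ethers and acetals do not react with LiAlH4.

Step 15
Reactants: 25 benzylic alcohol
Product: 26 3-[(1S)-2-[2,4-bis(methoxymethoxy)phenyl]-1-[3-methoxy-4-(methoxymethoxy)phenyl]ethyl]-5-methoxy-4-(methoxymethoxy)benzaldehyde
Conditions: MnO2 (activated, 15 equiv), CH2Cl2, rt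
Reagents that add atoms: none
Why: MnO2 oxidises the electron-rich benzylic alcohol selectively and stops at the aldehyde, leaving the doubly benzylic C1–H and the acetals alone.

Step 16
Reactants: 27 3,5-dihydroxybenzyl alcohol
Product: 28 [3,5-bis(methoxymethoxy)phenyl]methanol
Conditions: MOMCl (2.1 equiv), K2CO3 (2.5 equiv), acetone, 0 °C to rt
Reagents that add atoms: chloromethyl methyl ether (MOMCl), COCCl
Why: Chemoselective Williamson alkylation: carbonate ionises only the two phenols (not the benzylic alcohol), so the phenolates take up the MOM groups.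

Step 17
Reactants: 28 ring D benzylic alcohol
Product: 29 1-(bromomethyl)-3,5-bis(methoxymethoxy)benzene
Conditions: CBr4, PPh3, CH2Cl2, 0 °C
Reagents that add atoms: tetrabromomethane, BrC(Br)(Br)Br
Why: Appel bromination of the primary benzylic alcohol under neutral conditions that the MOM ethers tolerate.

Step 18
Reactants: 29 ring D benzylic bromide
Product: 30 diethyl [[3,5-bis(methoxymethoxy)phenyl]methyl]phosphonate
Conditions: P(OEt)3 (neat), 130 °C
Reagents that add atoms: triethyl phosphite, CCOP(OCC)OCC
Why: Michaelis–Arbuzov reaction: the phosphite displaces the benzylic bromide and the phosphonium intermediate is dealkylated by bromide to the phosphonate.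

Step 19
Reactants: 26 ring B aldehyde; 30 ring D phosphonate
Product: 31 1-[(1S)-2-[2,4-bis(methoxymethoxy)phenyl]-1-[3-methoxy-4-(methoxymethoxy)phenyl]ethyl]-5-[(E)-2-[3,5-bis(methoxymethoxy)phenyl]ethenyl]-3-methoxy-2-(methoxymethoxy)benzene
Conditions: KOt-Bu (1.3 equiv, added last), THF, 0 °C to rt
Reagents that add atoms: none
Why: Horner–Wadsworth–Emmons olefination: the stabilised benzylic phosphonate anion adds reversibly to the aryl aldehyde and eliminates to the (E)-stilbene, and the small excess of alkoxide, taken up by the phosphonate, should not epimerise C1.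

Step 20
Reactants: 31 penta-MOM stilbene
Product: 32 4-[(2S)-2-[5-[(E)-2-(3,5-dihydroxyphenyl)ethenyl]-2-hydroxy-3-methoxyphenyl]-2-(4-hydroxy-3-methoxyphenyl)ethyl]benzene-1,3-diol (CNP0254096.1)
Conditions: 3 M aq. HCl, MeOH, 45 °C, Ar, dark
Reagents that add atoms: none
Why: Acid-catalysed acetal cleavage (transacetalisation to dimethoxymethane in methanol) removes all five MOM groups, the solvent trapping the formaldehyde equivalent before it can alkylate resorcinol rings C and D, while the (E)-alkene and C1 are unaffected by dilute acid.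

Compound list

1 | 2,4-dihydroxyphenylacetic acid | O=C(O)Cc1ccc(O)cc1O | starting material
2 | methoxymethyl [2,4-bis(methoxymethoxy)phenyl]acetate | COCOC(=O)Cc1ccc(OCOC)cc1OCOC | intermediate
3 | [2,4-bis(methoxymethoxy)phenyl]acetaldehyde | O=CCc1ccc(OCOC)cc1OCOC | intermediate
4 | ethynyltrimethylsilane | C#C[Si](C)(C)C | starting material
5 | lithium (trimethylsilyl)acetylide (not isolated) | [Li]C#C[Si](C)(C)C | intermediate
6 | rac-1-[2,4-bis(methoxymethoxy)phenyl]-4-(trimethylsilyl)but-3-yn-2-ol | C[Si](C)(C)C#CC(O)Cc1ccc(OCOC)cc1OCOC | intermediate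
7 | rac-[3-bromo-4-[2,4-bis(methoxymethoxy)phenyl]but-1-yn-1-yl]trimethylsilane | C[Si](C)(C)C#CC(Br)Cc1ccc(OCOC)cc1OCOC | intermediate
8 | 4-bromo-2-methoxyphenol | COc1cc(Br)ccc1O | starting material
9 | 4-bromo-2-methoxy-1-(methoxymethoxy)benzene | COCOc1ccc(Br)cc1OC | intermediate
10 | [3-methoxy-4-(methoxymethoxy)phenyl]lithium (not isolated) | [Li]c1ccc(OCOC)c(OC)c1 | intermediate
11 | [3-methoxy-4-(methoxymethoxy)phenyl]boronic acid | OB(O)c1ccc(OCOC)c(OC)c1 | intermediate
12 | ethyl[3-methoxy-4-(methoxymethoxy)phenyl]zinc (not isolated) | CC[Zn]c1ccc(OCOC)c(OC)c1 | intermediate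
13 | [(3S)-4-[2,4-bis(methoxymethoxy)phenyl]-3-[3-methoxy-4-(methoxymethoxy)phenyl]but-1-yn-1-yl]trimethylsilane | COc1cc([C@H](Cc2ccc(OCOC)cc2OCOC)C#C[Si](C)(C)C)ccc1OCOC | intermediate
14 | 1-[(2R)-2-[3-methoxy-4-(methoxymethoxy)phenyl]but-3-yn-1-yl]-2,4-bis(methoxymethoxy)benzene | COc1cc([C@H](Cc2ccc(OCOC)cc2OCOC)C#C)ccc1OCOC | intermediate
15 | lithium acetylide of 14, C1 unchanged (not isolated) | COc1cc([C@H](Cc2ccc(OCOC)cc2OCOC)C#C[Li])ccc1OCOC | intermediate
16 | lithium ynolate, C1–C≡C–OLi, C1 unchanged (not isolated) | COc1cc([C@H](Cc2ccc(OCOC)cc2OCOC)C#CO[Li])ccc1OCOC | intermediate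
17 | [[(3S)-4-[2,4-bis(methoxymethoxy)phenyl]-3-[3-methoxy-4-(methoxymethoxy)phenyl]but-1-yn-1-yl]oxy]tri(propan-2-yl)silane | COc1cc([C@H](Cc2ccc(OCOC)cc2OCOC)C#CO[Si](C(C)C)(C(C)C)C(C)C)ccc1OCOC | intermediate
18 | methyl 2-oxo-2H-pyran-5-carboxylate (methyl coumalate) | COC(=O)c1ccc(=O)oc1 | starting material
19 | methyl 3-bromo-2-oxo-2H-pyran-5-carboxylate | COC(=O)c1cc(Br)c(=O)oc1 | intermediate
20 | methyl 4-bromo-7-[(1S)-2-[2,4-bis(methoxymethoxy)phenyl]-1-[3-methoxy-4-(methoxymethoxy)phenyl]ethyl]-3-oxo-8-[[tri(propan-2-yl)silyl]oxy]-2-oxabicyclo[2.2.2]octa-5,7-diene-6-carboxylate, both bridgehead diastereomers (not isolated) | COc1cc([C@H](Cc2ccc(OCOC)cc2OCOC)C2=C(O[Si](C(C)C)(C(C)C)C(C)C)C3(Br)C=C(C(=O)OC)C2OC3=O)ccc1OCOC | intermediate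
21 | methyl 3-bromo-5-[(1S)-2-[2,4-bis(methoxymethoxy)phenyl]-1-[3-methoxy-4-(methoxymethoxy)phenyl]ethyl]-4-[[tri(propan-2-yl)silyl]oxy]benzoate | COc1cc([C@H](Cc2ccc(OCOC)cc2OCOC)c2cc(C(=O)OC)cc(Br)c2O[Si](C(C)C)(C(C)C)C(C)C)ccc1OCOC | intermediate
22 | methyl 3-bromo-5-[(1S)-2-[2,4-bis(methoxymethoxy)phenyl]-1-[3-methoxy-4-(methoxymethoxy)phenyl]ethyl]-4-hydroxybenzoate, sodium phenolate in the flask (not isolated) | COc1cc([C@H](Cc2ccc(OCOC)cc2OCOC)c2cc(C(=O)OC)cc(Br)c2O)ccc1OCOC | intermediate
23 | methyl 3-[(1S)-2-[2,4-bis(methoxymethoxy)phenyl]-1-[3-methoxy-4-(methoxymethoxy)phenyl]ethyl]-4-hydroxy-5-methoxybenzoate | COc1cc([C@H](Cc2ccc(OCOC)cc2OCOC)c2cc(C(=O)OC)cc(OC)c2O)ccc1OCOC | intermediate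
24 | methyl 3-[(1S)-2-[2,4-bis(methoxymethoxy)phenyl]-1-[3-methoxy-4-(methoxymethoxy)phenyl]ethyl]-5-methoxy-4-(methoxymethoxy)benzoate | COc1cc([C@H](Cc2ccc(OCOC)cc2OCOC)c2cc(C(=O)OC)cc(OC)c2OCOC)ccc1OCOC | intermediate
25 | [3-[(1S)-2-[2,4-bis(methoxymethoxy)phenyl]-1-[3-methoxy-4-(methoxymethoxy)phenyl]ethyl]-5-methoxy-4-(methoxymethoxy)phenyl]methanol | COc1cc([C@H](Cc2ccc(OCOC)cc2OCOC)c2cc(CO)cc(OC)c2OCOC)ccc1OCOC | intermediate
26 | 3-[(1S)-2-[2,4-bis(methoxymethoxy)phenyl]-1-[3-methoxy-4-(methoxymethoxy)phenyl]ethyl]-5-methoxy-4-(methoxymethoxy)benzaldehyde | COc1cc([C@H](Cc2ccc(OCOC)cc2OCOC)c2cc(C=O)cc(OC)c2OCOC)ccc1OCOC | intermediate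
27 | 3,5-dihydroxybenzyl alcohol | OCc1cc(O)cc(O)c1 | starting material
28 | [3,5-bis(methoxymethoxy)phenyl]methanol | COCOc1cc(CO)cc(OCOC)c1 | intermediate
29 | 1-(bromomethyl)-3,5-bis(methoxymethoxy)benzene | COCOc1cc(CBr)cc(OCOC)c1 | intermediate
30 | diethyl [[3,5-bis(methoxymethoxy)phenyl]methyl]phosphonate | CCOP(=O)(Cc1cc(OCOC)cc(OCOC)c1)OCC | intermediate
31 | 1-[(1S)-2-[2,4-bis(methoxymethoxy)phenyl]-1-[3-methoxy-4-(methoxymethoxy)phenyl]ethyl]-5-[(E)-2-[3,5-bis(methoxymethoxy)phenyl]ethenyl]-3-methoxy-2-(methoxymethoxy)benzene | COc1cc([C@H](Cc2ccc(OCOC)cc2OCOC)c2cc(/C=C/c3cc(OCOC)cc(OCOC)c3)cc(OC)c2OCOC)ccc1OCOC | intermediate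
32 | 4-[(2S)-2-[5-[(E)-2-(3,5-dihydroxyphenyl)ethenyl]-2-hydroxy-3-methoxyphenyl]-2-(4-hydroxy-3-methoxyphenyl)ethyl]benzene-1,3-diol (CNP0254096.1) | COc1cc([C@H](Cc2ccc(O)cc2O)c2cc(/C=C/c3cc(O)cc(O)c3)cc(OC)c2O)ccc1O | target

Total step count: 20. Longest linear sequence: 14 steps (1–4, 7–9, 11–15, 19, 20). Steps 5–6 (ring A), 10 (pyranone) and 16–18 (ring D phosphonate) are side branches.

Steps most likely to fail

1. Step 11 (the one step flagged as new chemistry). The ynol ether may be consumed by thermal 1,3-silyl migration to a silylketene. Attack at pyranone C6 may also be followed by opening of the pyranone in place of ring closure, or the hindered alkyne carbon may react too slowly, so that long heating erodes material and possibly C1. The fallback uses known chemistry: ring B is brought in intact and C1 is set by a stereoconvergent nickel/bis(oxazoline) Negishi arylation of a racemic secondary benzylic methanesulfonate, in which rings A and B enter in different roles (nucleophile and electrophile). It sets out from aldehyde 3 and aryllithium 10 and comes back to the route at aldehyde 26. Commercial 5-bromovanillin would be converted (MOMCl, i-Pr2NEt) into 3-bromo-5-methoxy-4-(methoxymethoxy)benzaldehyde F1 and then (HC(OMe)3, cat. pyridinium tosylate, MeOH) into 1-bromo-5-(dimethoxymethyl)-3-methoxy-2-(methoxymethoxy)benzene F2. Bromine–lithium exchange on F2 (n-BuLi, THF, −78 °C) and addition to 3 would give rac-2-[2,4-bis(methoxymethoxy)phenyl]-1-[5-(dimethoxymethyl)-3-methoxy-2-(methoxymethoxy)phenyl]ethan-1-ol F3. Mesylation in the flask (MsCl, Et3N) would give the racemic methanesulfonate F4. This would be coupled at −45 °C with iodo[3-methoxy-4-(methoxymethoxy)phenyl]zinc F5 (from 10 and ZnI2) under NiBr2(diglyme), a chiral bis(oxazoline) ligand and LiI, to give the (S)-1,1-diarylalkane dimethyl acetal F6. Mild acetal hydrolysis (pyridinium tosylate, wet acetone; MOM ethers survive) would deliver 26, and steps 19 and 20 follow unchanged.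

2. Step 7. The aryl–nickel complex may capture the propargylic radical with too little facial discrimination, or the homobenzylic bromide may be lost by elimination to the conjugated enyne before coupling. The fallback sets C1 by conjugate arylation and reaches the ynolate from an ester of the same oxidation level. It sets out from aldehyde 3 and boronic acid 11 and comes back at lithium ynolate 16, which is silylated to 17 as in the last operation of step 9 (steps 4, 7 and 8 are bypassed). Wittig olefination of 3 with Ph3P=CHCO2Et would give ethyl (2E)-4-[2,4-bis(methoxymethoxy)phenyl]but-2-enoate F7. Hayashi–Miyaura 1,4-addition of 11 under Rh(acac)(C2H4)2/BINAP (dioxane–water, 100 °C; ligand antipode chosen for the 3R ester) would give ethyl (3R)-4-[2,4-bis(methoxymethoxy)phenyl]-3-[3-methoxy-4-(methoxymethoxy)phenyl]butanoate F8, with C1 set by catalyst control and never adjacent to a carbonyl. Two rounds of enolate bromination (LiN(SiMe3)2, BrCF2CF2Br, −78 °C) would give the α,α-dibromo ester F9. t-BuLi (4 equiv, THF, −78 to 0 °C) would convert F9 by double bromine–lithium exchange and loss of ethoxide into 16.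

3. Step 9. Oxygen transfer to the hindered acetylide may be incomplete, the acetylide and the acidic C1–H may exchange protons during the hours at 0 °C (allene formation, loss of configuration), or the ynolate may be silylated on carbon to a silylketene. The fallback reaches the ynolate through an alkynyl sulfonate and never holds a free acetylide at 0 °C. It sets out from alkyne 14 and comes back at lithium ynolate 16. Alkyne 14 with [hydroxy(tosyloxy)iodo]benzene (CH2Cl2, desiccant, rt) would give the alkynyl(phenyl)iodonium tosylate F10. CuOTf-catalysed collapse of F10 in MeCN would give the alkynyl 4-methylbenzenesulfonate F11. MeLi (THF, −78 °C) attacks sulfur in F11 and releases 16, which i-Pr3SiOTf converts to 17.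

Further compounds

F1 | step 11 | 3-bromo-5-methoxy-4-(methoxymethoxy)benzaldehyde | COCOc1c(Br)cc(C=O)cc1OC
F2 | step 11 | 1-bromo-5-(dimethoxymethyl)-3-methoxy-2-(methoxymethoxy)benzene | COCOc1c(Br)cc(C(OC)OC)cc1OC
F3 | step 11 | rac-2-[2,4-bis(methoxymethoxy)phenyl]-1-[5-(dimethoxymethyl)-3-methoxy-2-(methoxymethoxy)phenyl]ethan-1-ol | COCOc1ccc(CC(O)c2cc(C(OC)OC)cc(OC)c2OCOC)c(OCOC)c1
F4 | step 11 | rac-2-[2,4-bis(methoxymethoxy)phenyl]-1-[5-(dimethoxymethyl)-3-methoxy-2-(methoxymethoxy)phenyl]ethyl methanesulfonate | COCOc1ccc(CC(OS(C)(=O)=O)c2cc(C(OC)OC)cc(OC)c2OCOC)c(OCOC)c1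
F5 | step 11 | iodo[3-methoxy-4-(methoxymethoxy)phenyl]zinc | COCOc1ccc([Zn]I)cc1OC
F6 | step 11 | 1-[(1S)-2-[2,4-bis(methoxymethoxy)phenyl]-1-[3-methoxy-4-(methoxymethoxy)phenyl]ethyl]-5-(dimethoxymethyl)-3-methoxy-2-(methoxymethoxy)benzene | COc1cc([C@H](Cc2ccc(OCOC)cc2OCOC)c2cc(C(OC)OC)cc(OC)c2OCOC)ccc1OCOC
F7 | step 7 | ethyl (2E)-4-[2,4-bis(methoxymethoxy)phenyl]but-2-enoate | CCOC(=O)/C=C/Cc1ccc(OCOC)cc1OCOC
F8 | step 7 | ethyl (3R)-4-[2,4-bis(methoxymethoxy)phenyl]-3-[3-methoxy-4-(methoxymethoxy)phenyl]butanoate | COc1cc([C@H](Cc2ccc(OCOC)cc2OCOC)CC(=O)OCC)ccc1OCOC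
F9 | step 7 | ethyl (3S)-2,2-dibromo-4-[2,4-bis(methoxymethoxy)phenyl]-3-[3-methoxy-4-(methoxymethoxy)phenyl]butanoate | COc1cc([C@H](Cc2ccc(OCOC)cc2OCOC)C(Br)(Br)C(=O)OCC)ccc1OCOC
F10 | step 9 | [(3S)-4-[2,4-bis(methoxymethoxy)phenyl]-3-[3-methoxy-4-(methoxymethoxy)phenyl]but-1-yn-1-yl](phenyl)iodonium 4-methylbenzenesulfonate | COc1cc([C@H](Cc2ccc(OCOC)cc2OCOC)C#C[I+]c2ccccc2)ccc1OCOC.Cc1ccc(cc1)S(=O)(=O)[O-]
F11 | step 9 | (3S)-4-[2,4-bis(methoxymethoxy)phenyl]-3-[3-methoxy-4-(methoxymethoxy)phenyl]but-1-yn-1-yl 4-methylbenzenesulfonate | COc1cc([C@H](Cc2ccc(OCOC)cc2OCOC)C#COS(=O)(=O)c2ccc(C)cc2)ccc1OCOC
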